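**Plan**
1. Retrosynthesis: ring C is opened at C3–C2 and O1–C8a together, giving the B-ring aldehyde 14 and the enol silane 11 of a 2'-fluoroacetophenone. Ring A is then cut at its two C–prenyl bonds and the C4a–acetyl bond back to 5-fluororesorcinol, and ring B at C5'–prenyl back to 5-bromovanillin.
2. Enabling feature: the C4 carbonyl makes C3 a nucleophile and, being ortho to C8a on ring A, makes a C8a–F bond an SNAr site, while the oxygens on C5 and C7 are meta to C8a. C3–C4–C4a–C8a(F) therefore behaves as a benzo-fused 1-leaving-group-3-siloxy diene that takes up the aldehyde C2=O1 in a formal hetero-[4+2].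
3. Forward order: ring A is fully substituted first by three directed metalations (each ring C–H of the bis-MOM ether is flanked by two directing groups). Ring B is prenylated by cross-coupling, ring C is closed last in one flask, and the three MOM groups are then removed.
4. Stereochemistry: the only stereocentre, C2 (S), is set by a chiral boron Lewis acid when the C3–C2 bond forms. Its C2–O1 bond comes in with the aldehyde and is never formed at C2, so ring closure bypasses the reversible chalcone/oxa-Michael manifold.

Key step: step 8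

Assumption: the (R)-tryptophan-derived oxazaborolidinone is taken to deliver the enol silane to the Si face of the aldehyde (giving 2S); if a pilot run shows the opposite sense, the (S)-tryptophan catalyst is used with no other change.

**Step 1**
Reactants: 1 5-fluororesorcinol
Product: 2 1-fluoro-3,5-bis(methoxymethoxy)benzene
Conditions: MOMCl, i-Pr2NEt, CH2Cl2, 0 °C to rt
Reagents that add atoms: chloromethyl methyl ether, COCCl
Why: O-alkylation of both phenols (acetal formation) should give the bis-MOM ether, whose groups later direct metalation and come off under mild acid.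

**Step 2**
Reactants: 2 1-fluoro-3,5-bis(methoxymethoxy)benzene
Product: 4 5-fluoro-1,3-bis(methoxymethoxy)-2-(3-methylbut-2-en-1-yl)benzene, via aryllithium 3 (not isolated)
Conditions: n-BuLi, THF, –78 to –20 °C; CuBr·SMe2 (10 mol%), prenyl bromide, –78 to 0 °C
Reagents that add atoms: 1-bromo-3-methylbut-2-ene, CC(C)=CCBr
Why: Directed ortho metalation should occur at the C–H between the two MOM ethers (double chelation, no TMEDA, and a lithio species with no ortho fluorine), and Cu-catalysed SN2 allylation should then give the linear prenyl arene.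

**Step 3**
Reactants: 4 5-fluoro-1,3-bis(methoxymethoxy)-2-(3-methylbut-2-en-1-yl)benzene
Product: 6 1-fluoro-3,5-bis(methoxymethoxy)-2,4-bis(3-methylbut-2-en-1-yl)benzene, via aryllithium 5 (not isolated)
Conditions: s-BuLi, TMEDA, THF, –78 °C; CuBr·SMe2 (10 mol%), prenyl bromide, –78 to –40 °C
Reagents that add atoms: 1-bromo-3-methylbut-2-ene, CC(C)=CCBr
Why: Directed ortho metalation at one of the two equivalent C–H positions flanked by F and OMOM, held at –78 °C so the ortho-fluoroaryllithium does not lose LiF, followed by Cu-catalysed allylation, should install the second prenyl group.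

**Step 4**
Reactants: 6 1-fluoro-3,5-bis(methoxymethoxy)-2,4-bis(3-methylbut-2-en-1-yl)benzene
Product: 9 1-[2-fluoro-4,6-bis(methoxymethoxy)-3,5-bis(3-methylbut-2-en-1-yl)phenyl]ethan-1-one, via aryllithium 7 (not isolated), via tetrahedral adduct 8 (not isolated)
Conditions: s-BuLi, TMEDA, THF, –78 °C; MeC(O)N(Me)OMe, –78 to –20 °C; then H2O
Reagents that add atoms: N-methoxy-N-methylacetamide, CC(=O)N(C)OC
Why: Directed ortho metalation of the last ring C–H and acyl substitution on a Weinreb amide should give the methyl ketone, because the chelated adduct 8 persists until work-up and prevents over-addition.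

**Step 5**
Reactants: 9 1-[2-fluoro-4,6-bis(methoxymethoxy)-3,5-bis(3-methylbut-2-en-1-yl)phenyl]ethan-1-one
Product: 11 {1-[2-fluoro-4,6-bis(methoxymethoxy)-3,5-bis(3-methylbut-2-en-1-yl)phenyl]ethenyl}oxy(trimethyl)silane, via lithium enolate 10 (not isolated)
Conditions: LDA, THF, –78 °C; TMSCl, –78 to 0 °C; non-aqueous work-up, used crude
Reagents that add atoms: chlorotrimethylsilane, C[Si](C)(C)Cl
Why: Kinetic enolisation of the methyl ketone (no ring C–H remains) and O-silylation should give the enol silane needed for the Mukaiyama aldol addition.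

**Step 6**
Reactants: 12 5-bromovanillin
Product: 13 3-bromo-5-methoxy-4-(methoxymethoxy)benzaldehyde
Conditions: MOMCl, i-Pr2NEt, CH2Cl2, 0 °C to rt
Reagents that add atoms: chloromethyl methyl ether, COCCl
Why: O-alkylation of the acidic phenol (acetal formation) should mask it for the Lewis acid and fluoride conditions of the key step.

**Step 7**
Reactants: 13 3-bromo-5-methoxy-4-(methoxymethoxy)benzaldehyde
Product: 14 3-methoxy-4-(methoxymethoxy)-5-(3-methylbut-2-en-1-yl)benzaldehyde
Conditions: Bu3Sn(prenyl), Pd(PPh3)4 (5 mol%), DMF, 90 °C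
Reagents that add atoms: tributyl(3-methylbut-2-en-1-yl)stannane, CCCC[Sn](CCCC)(CCCC)CC=C(C)C
Why: Stille cross-coupling of the aryl bromide with the allylic stannane should give the linear prenyl arene (coupling at the unsubstituted terminus), with aldehyde and MOM ether inert.

**Step 8**
Reactants: 11 {1-[2-fluoro-4,6-bis(methoxymethoxy)-3,5-bis(3-methylbut-2-en-1-yl)phenyl]ethenyl}oxy(trimethyl)silane; 14 3-methoxy-4-(methoxymethoxy)-5-(3-methylbut-2-en-1-yl)benzaldehyde
Product: 16 (2S)-2-[3-methoxy-4-(methoxymethoxy)-5-(3-methylbut-2-en-1-yl)phenyl]-5,7-bis(methoxymethoxy)-6,8-bis(3-methylbut-2-en-1-yl)-2,3-dihydro-4H-chromen-4-one, via silyl aldol 15 (not isolated)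
Conditions: B-n-butyl oxazaborolidinone from N-tosyl-(R)-tryptophan (20 mol%), EtCN, –78 °C; then TBAT (0.4 equiv), THF/DMF, –78 to 0 °C; pH 7 buffer
Reagents that add atoms: none
Why: Proposed new method: the boron Lewis acid activates aldehyde 14 and the enol silane 11 adds through an open transition state with silyl transfer to oxygen, so the C3–C2 bond forms as in a catalytic asymmetric Mukaiyama aldol addition (the closest known reaction type, established for aryl methyl ketone enol silanes with aromatic aldehydes) and the aldolate is held as silyl ether 15, which cannot revert. Fluoride then removes the silyl group and the alkoxide adds to C8a, ortho to the C4 carbonyl, and expels fluoride (intramolecular SNAr; the closest known types are the fluoride-catalysed etherification of silyl ethers with acyl-activated aryl fluorides and the two-stage aldol/cyclisation course of hetero-Diels–Alder reactions of 1-alkoxy-3-siloxy dienes with aldehydes), and the fluoride set free desilylates the next molecule of 15, so a substoichiometric charge should suffice and the alkoxide stays at low concentration. The pyranone ring closes by a 6-endo-trig addition–elimination at C8a, the C4a=C8a bond inside the new ring relaying the charge to the C4 carbonyl, in the same geometric sense as the oxa-Michael closure of 2'-hydroxychalcones. C2 is set in the aldol stage by the catalyst, whose indole ring is expected to cover the Re face of the boron-bound aldehyde so that C3 arrives at the Si face, and it is not touched in the ring closure because the C2–O1 bond comes in with the aldehyde. The step needs ring closure to be faster than retro-aldol cleavage and E1cB loss of the β-oxygen, which is served by the low temperature, the fluoride relay and a Meisenheimer complex whose charge lies on C4a/C4=O, C6 and C8 and not on the oxygen-bearing C5 and C7 (both meta to C8a); no regiochemical issue arises because ring A carries a single fluorine and no free position.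

**Step 9**
Reactants: 16 (2S)-2-[3-methoxy-4-(methoxymethoxy)-5-(3-methylbut-2-en-1-yl)phenyl]-5,7-bis(methoxymethoxy)-6,8-bis(3-methylbut-2-en-1-yl)-2,3-dihydro-4H-chromen-4-one
Product: 17 (2S)-5,7-dihydroxy-2-[4-hydroxy-3-methoxy-5-(3-methylbut-2-en-1-yl)phenyl]-6,8-bis(3-methylbut-2-en-1-yl)-2,3-dihydro-4H-chromen-4-one
Conditions: HCl (3 M in MeOH), 40 °C, stopped at full conversion
Reagents that add atoms: none
Why: Acid-catalysed acetal cleavage (transacetalisation to methanol) of the three aryl MOM ethers should free the phenols, while the trisubstituted olefins and the C2 centre (no base, hence no ring opening to the chalcone) are expected to survive the mild methanolic acid.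

**Compound list**
1 | 5-fluororesorcinol (5-fluorobenzene-1,3-diol) | Oc1cc(O)cc(F)c1 | starting material
2 | 1-fluoro-3,5-bis(methoxymethoxy)benzene | COCOc1cc(F)cc(OCOC)c1 | intermediate
3 | [4-fluoro-2,6-bis(methoxymethoxy)phenyl]lithium | [Li]c1c(OCOC)cc(F)cc1OCOC | intermediate (not isolated)
4 | 5-fluoro-1,3-bis(methoxymethoxy)-2-(3-methylbut-2-en-1-yl)benzene | COCOc1cc(F)cc(OCOC)c1CC=C(C)C | intermediate
5 | [6-fluoro-2,4-bis(methoxymethoxy)-3-(3-methylbut-2-en-1-yl)phenyl]lithium | [Li]c1c(F)cc(OCOC)c(CC=C(C)C)c1OCOC | intermediate (not isolated)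
6 | 1-fluoro-3,5-bis(methoxymethoxy)-2,4-bis(3-methylbut-2-en-1-yl)benzene | COCOc1cc(F)c(CC=C(C)C)c(OCOC)c1CC=C(C)C | intermediate
7 | [2-fluoro-4,6-bis(methoxymethoxy)-3,5-bis(3-methylbut-2-en-1-yl)phenyl]lithium | [Li]c1c(F)c(CC=C(C)C)c(OCOC)c(CC=C(C)C)c1OCOC | intermediate (not isolated)
8 | lithium 1-[2-fluoro-4,6-bis(methoxymethoxy)-3,5-bis(3-methylbut-2-en-1-yl)phenyl]-1-[methoxy(methyl)amino]ethan-1-olate (racemic tetrahedral adduct) | CC(O[Li])(N(C)OC)c1c(F)c(CC=C(C)C)c(OCOC)c(CC=C(C)C)c1OCOC | intermediate (not isolated)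
9 | 1-[2-fluoro-4,6-bis(methoxymethoxy)-3,5-bis(3-methylbut-2-en-1-yl)phenyl]ethan-1-one | CC(=O)c1c(F)c(CC=C(C)C)c(OCOC)c(CC=C(C)C)c1OCOC | intermediate
10 | lithium 1-[2-fluoro-4,6-bis(methoxymethoxy)-3,5-bis(3-methylbut-2-en-1-yl)phenyl]ethen-1-olate | C=C(O[Li])c1c(F)c(CC=C(C)C)c(OCOC)c(CC=C(C)C)c1OCOC | intermediate (not isolated)
11 | {1-[2-fluoro-4,6-bis(methoxymethoxy)-3,5-bis(3-methylbut-2-en-1-yl)phenyl]ethenyl}oxy(trimethyl)silane | C=C(O[Si](C)(C)C)c1c(F)c(CC=C(C)C)c(OCOC)c(CC=C(C)C)c1OCOC | intermediate
12 | 5-bromovanillin (3-bromo-4-hydroxy-5-methoxybenzaldehyde) | COc1cc(C=O)cc(Br)c1O | starting material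
13 | 3-bromo-5-methoxy-4-(methoxymethoxy)benzaldehyde | COCOc1c(Br)cc(C=O)cc1OC | intermediate
14 | 3-methoxy-4-(methoxymethoxy)-5-(3-methylbut-2-en-1-yl)benzaldehyde | COCOc1c(CC=C(C)C)cc(C=O)cc1OC | intermediate
15 | (3S)-1-[2-fluoro-4,6-bis(methoxymethoxy)-3,5-bis(3-methylbut-2-en-1-yl)phenyl]-3-[3-methoxy-4-(methoxymethoxy)-5-(3-methylbut-2-en-1-yl)phenyl]-3-[(trimethylsilyl)oxy]propan-1-one | COc1cc([C@@H](O[Si](C)(C)C)CC(=O)c2c(F)c(CC=C(C)C)c(OCOC)c(CC=C(C)C)c2OCOC)cc(CC=C(C)C)c1OCOC | intermediate (not isolated)
16 | (2S)-2-[3-methoxy-4-(methoxymethoxy)-5-(3-methylbut-2-en-1-yl)phenyl]-5,7-bis(methoxymethoxy)-6,8-bis(3-methylbut-2-en-1-yl)-2,3-dihydro-4H-chromen-4-one | COc1cc([C@@H]2CC(=O)c3c(OCOC)c(CC=C(C)C)c(OCOC)c(CC=C(C)C)c3O2)cc(CC=C(C)C)c1OCOC | intermediate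
17 | (2S)-5,7-dihydroxy-2-[4-hydroxy-3-methoxy-5-(3-methylbut-2-en-1-yl)phenyl]-6,8-bis(3-methylbut-2-en-1-yl)-2,3-dihydro-4H-chromen-4-one (CNP0235424.1) | COc1cc([C@@H]2CC(=O)c3c(O)c(CC=C(C)C)c(O)c(CC=C(C)C)c3O2)cc(CC=C(C)C)c1O | target

**Totals**
Total step count: 9. Longest linear sequence: 7 steps (steps 1, 2, 3, 4, 5, 8, 9).

**Steps most likely to fail**

1. Step 8 (proposed new method). Once fluoride releases the alkoxide, retro-aldol cleavage or E1cB loss of the β-oxygen may outrun ring closure, re-addition of the fragments may erode the enantiomeric purity, and the hindered enol silane may add with insufficient facial selectivity. The fallback makes the two bonds in separate, known operations, setting out from ketone 9 and aldehyde 14. Claisen–Schmidt condensation (KOH, EtOH, 0 °C to rt) should give the (E)-2'-fluorochalcone F1. Nucleophilic Juliá–Colonna epoxidation (poly-D-leucine, urea–H2O2, DBU, THF), which attacks only the enone and not the three prenyl olefins, should give the (2S,3R)-epoxy ketone F2 (the antipode of the poly-L-leucine product). SmI2 (THF/MeOH, –90 °C) should cleave the Cα–O bond to the (S)-β-hydroxy ketone F3 with the carbinol centre untouched. F3, as its chelated sodium alkoxide (NaH, THF/DMF, 0 °C), should then close by intramolecular SNAr and rejoin the route at 16.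

2. Step 4. The ortho-fluoroaryllithium may lose LiF to an aryne before it is acylated, or may be quenched by proton transfer from the acetyl group of the amide because the carbanion is hindered. The fallback sets out from 6: the aryllithium 7 is trapped at –78 °C with acetaldehyde, a faster and smaller electrophile, to give the secondary benzylic alcohol F4. Dess–Martin periodinane (NaHCO3, CH2Cl2, rt) should oxidise F4 to rejoin the route at ketone 9.

3. Step 9. Under Brønsted acid the freed phenols may add to the neighbouring prenyl double bonds (chroman formation), and the hindered 7-O acetal may cleave incompletely. The fallback sets out from 16 and avoids acid solvolysis: the acetals are exchanged for silyl ethers under buffered aprotic conditions (TMSOTf, 2,2'-bipyridyl, MeCN, 0 °C) to give the tris(trimethylsilyl) ether F5. F5 is then hydrolysed at neutral pH (water, rt) to arrive at 17.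

**Further compounds**
F1 | step 8 | (2E)-1-[2-fluoro-4,6-bis(methoxymethoxy)-3,5-bis(3-methylbut-2-en-1-yl)phenyl]-3-[3-methoxy-4-(methoxymethoxy)-5-(3-methylbut-2-en-1-yl)phenyl]prop-2-en-1-one | COc1cc(/C=C/C(=O)c2c(F)c(CC=C(C)C)c(OCOC)c(CC=C(C)C)c2OCOC)cc(CC=C(C)C)c1OCOC
F2 | step 8 | [2-fluoro-4,6-bis(methoxymethoxy)-3,5-bis(3-methylbut-2-en-1-yl)phenyl]{(2S,3R)-3-[3-methoxy-4-(methoxymethoxy)-5-(3-methylbut-2-en-1-yl)phenyl]oxiran-2-yl}methanone | COc1cc([C@H]2O[C@@H]2C(=O)c3c(F)c(CC=C(C)C)c(OCOC)c(CC=C(C)C)c3OCOC)cc(CC=C(C)C)c1OCOC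
F3 | step 8 | (3S)-1-[2-fluoro-4,6-bis(methoxymethoxy)-3,5-bis(3-methylbut-2-en-1-yl)phenyl]-3-hydroxy-3-[3-methoxy-4-(methoxymethoxy)-5-(3-methylbut-2-en-1-yl)phenyl]propan-1-one | COc1cc([C@@H](O)CC(=O)c2c(F)c(CC=C(C)C)c(OCOC)c(CC=C(C)C)c2OCOC)cc(CC=C(C)C)c1OCOC
F4 | step 4 | 1-[2-fluoro-4,6-bis(methoxymethoxy)-3,5-bis(3-methylbut-2-en-1-yl)phenyl]ethan-1-ol (racemic) | CC(O)c1c(F)c(CC=C(C)C)c(OCOC)c(CC=C(C)C)c1OCOC
F5 | step 9 | (2S)-2-{3-methoxy-5-(3-methylbut-2-en-1-yl)-4-[(trimethylsilyl)oxy]phenyl}-6,8-bis(3-methylbut-2-en-1-yl)-5,7-bis[(trimethylsilyl)oxy]-2,3-dihydro-4H-chromen-4-one | COc1cc([C@@H]2CC(=O)c3c(O[Si](C)(C)C)c(CC=C(C)C)c(O[Si](C)(C)C)c(CC=C(C)C)c3O2)cc(CC=C(C)C)c1O[Si](C)(C)C
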